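Choosing what to do with this flask at 12 min is weighed here with one time constant, the leak time.

| setting | delta | theta | flask |
|---|---|---|---|
| starting material | 0.050 M | 0.075 M | 0.050 M |
| temperature | 90 °C | 85 °C | 90 °C |
| remark | the very flask that is asked about, followed so far | run made earlier |  |
| time |  |  | 12 min |

delta run (percent of the starting material charged)

| time / min | product / % | starting material / % |
|---|---|---|
| 1.00 | 27.1 | 17.8 |
| 2.00 | 35.0 | 4.2 |
| 3.00 | 34.4 | 0 |
| 4.00 | 35.9 | 0 |
| 5.00 | 37.0 | 0.6 |
| 6.00 | 37.3 | 0.2 |
| 8.00 | 39.7 | 2.7 |

theta run (percent of the starting material charged)

| time / s | product / % | starting material / % |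
|---|---|---|
| 10.0 | 5.4 | 81.6 |
| 12.0 | 6.0 | 78.8 |
| 20.0 | 10.2 | 68.1 |
| 30.0 | 12.2 | 55.1 |
| 50.0 | 17.9 | 38.6 |
| 60.0 | 20.9 | 33.2 |
| 120 | 29.4 | 11.5 |

(scatter of a reading: 1 percentage point)

- dawn: at 12 min raise the temperature by 25 K, then wait 4.0 min
- autumn: change nothing and wait 4.0 min more
- midnight: at 12 min take out 90% of the product then present, then wait 4.0 min
- dusk: at 12 min add starting material, 50.0% of the amount charged, then wait 4.0 min

- product that was removed still counts
- additions bring no volume worth counting

- product, in percent of the starting material first charged, at 12 min
- the remedy with the largest gain of product, or "none" below 2 percentage points (dawn / autumn / midnight / dusk / none)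
- product present, with what was taken out counted in, in percent of the starting material first charged, after dawn
- product present, with what was taken out counted in, in percent of the starting material first charged, after autumn

Theta is the nearest simulated run, and one molecule can be followed through both. At 2 min theta has turned 88.5% of its starting material into other things, and product holds 33.2% of that share. Delta at 1.00 min gives 33.0%. So in both runs a molecule leaving starting material reaches product in about a third of cases. Delta stands higher at the same time, 35.0% against 29.4%, with less [starting material] left, 4.2% against 11.5%.

The other cases look delayed rather than lost. At 6.00 min delta holds 62.5% of its charge in an unseen reservoir, while product still creeps up by a fraction 0.00783 /min of the charge. The reservoir divided by that creep is the leak time, 79.8 min, a reading with the scatter of its two ends.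

The reckoning here gives 42.8% at 12 min, and autumn gains 3.1 percentage points; midnight is reckoned like autumn. Dusk gains 20 points. Read as first-order decay, which sets the two charges aside, starting material is lost 1.60 times as fast in delta as in theta. Dawn's rise spans 5 such gaps between their temperatures, which shortens the leak time by a factor of 10.4, if the leak heats like the loss. Dawn then gains 23 points, so this reckoning picks dawn, narrowly.

The forecast says 43% now, 46.5% after autumn, 62% after dawn, and picks dusk. Its dawn figure assumes heat that “speeds it about sixfold”, where the reckoning here takes the factor of 10.4.

    starting material → product (k = 0.00886 /s, Ea = 102 kJ/mol)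
    starting material ⇌ intermediate A (K = 0.180, k = 0.00239 /s, Ea = 114 kJ/mol, ΔH = −32.0 kJ/mol)
    starting material ⇌ intermediate B (K = 34.4, k = 0.0200 /s, Ea = 104 kJ/mol, ΔH = −59.0 kJ/mol)
    intermediate A → product (k = 0.0186 /s, Ea = 85.0 kJ/mol)
    (constants at 90 °C)

The flask gives 41.7% at 12 min, with 57.1% in intermediate B, its resting state; autumn ends at 44.4%, dawn at 84.8%, and dawn gains 43 points against 21 points for dusk. At 12.0 min in the flask, by forward rates alone, starting material enters intermediate B 2.3 times as fast as it forms product directly. Dawn's gain, set against that store, means a leak time near 2.84 min at the raised temperature, shorter by a factor of 28.1. The neighbour kept at 105 °C holds 21.5% in intermediate B at 12 min; taking theta's reading of 66.8% as the share sent there, that means a leak time near 10.6 min, shorter by a factor of 7.53.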